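**Strategy.** The route rests on recognising C3 of the chromanone ring as the carbene carbon of a diaryl α-diazo ketone: it carries ring B (C1'), the C4 carbonyl attached to ring A, an oxygen and the C2 methylene. One catalytic operation joins this carbene to 4-methoxybenzyl alcohol (C3–O) and formaldehyde (C2–C3) and sets the sole stereocentre under a chiral phosphoric acid. The precursor is the diazo deoxybenzoin whose ring B is masked as the 2',3'-acetonide and whose ring A bears 4-OMOM and an ortho fluorine. The fluorine is later displaced by the new primary alkoxide to close O1–C8a, and two deprotections finish the synthesis.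

Key step: step 9

Assumption: which antipode of the chiral phosphoric acid delivers the (R) centre cannot be assigned with certainty in advance; both are commercially available, and a test run settles the choice.

Abbreviation: ArB = 7-methoxy-2,2-dimethyl-6-(2-methylbut-3-en-2-yl)-1,3-benzodioxol-4-yl, that is ring B with the 2',3'-acetonide, 4'-OMe and 5'-(1,1-dimethylallyl) group, attached through C1'.

Step 1
Reactants: 1 pyrogallol
Product: 2 2,2-dimethyl-1,3-benzodioxol-4-ol (pyrogallol acetonide)
Conditions: 2,2-dimethoxypropane, p-TsOH (cat.), toluene, reflux, MeOH distilled off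
Reagents that add atoms: 2,2-dimethoxypropane, COC(C)(C)OC
Why: Acid-catalysed ketal exchange can only bridge two adjacent hydroxyls, and either adjacent pair of the symmetric triol gives the same five-membered ketal with one phenol left free.

Step 2
Reactants: 2 pyrogallol acetonide; 3 prenyl bromide
Product: 4 2,2-dimethyl-4-[(3-methylbut-2-en-1-yl)oxy]-1,3-benzodioxole
Conditions: K2CO3, acetone, reflux
Reagents that add atoms: none
Why: Williamson etherification of the only phenol with a primary allylic bromide, and carbonate in acetone favours O- over C-alkylation.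

Step 3
Reactants: 4 prenyl ether
Product: 6 2,2-dimethyl-5-(2-methylbut-3-en-2-yl)-1,3-benzodioxol-4-ol, via ortho dienone 5 (not isolated)
Conditions: PhNEt2, 190 °C, sealed tube, Ar
Reagents that add atoms: none
Why: Aromatic Claisen rearrangement: the [3,3] shift delivers the prenyl group with allylic inversion to the only unsubstituted ortho carbon (C5), and the basic solvent speeds tautomerisation of dienone 5 to the 1,1-dimethylallyl phenol.

Step 4
Reactants: 6 ortho-(1,1-dimethylallyl) phenol
Product: 7 7-bromo-2,2-dimethyl-5-(2-methylbut-3-en-2-yl)-1,3-benzodioxol-4-ol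
Conditions: NBS (1.0 equiv), MeCN, −30 → 0 °C, dark
Reagents that add atoms: N-bromosuccinimide, O=C1CCC(=O)N1Br
Why: Electrophilic aromatic bromination is steered by the free phenol to its para carbon C7 (both ortho carbons are substituted, and C7 is also ortho to a ring oxygen), and this very electron-rich ring should react at low temperature faster than the hindered monosubstituted alkene; brominating before O-methylation is chosen because the phenol is a stronger and unambiguous director.

Step 5
Reactants: 7 bromophenol
Product: 8 7-bromo-4-methoxy-2,2-dimethyl-5-(2-methylbut-3-en-2-yl)-1,3-benzodioxole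
Conditions: MeI, K2CO3, DMF, 40 °C
Reagents that add atoms: iodomethane, CI
Why: Williamson O-methylation of the flanked phenoxide with a small electrophile in a polar aprotic solvent.

Step 6
Reactants: 9 2'-fluoro-4'-hydroxyacetophenone
Product: 10 1-[2-fluoro-4-(methoxymethoxy)phenyl]ethanone
Conditions: MOMCl, i-Pr2NEt, CH2Cl2, 0 °C → rt
Reagents that add atoms: chloromethyl methyl ether, COCCl
Why: O-alkylation of the phenol as its MOM acetal, which keeps this oxygen out of the later carbene step and stops a para phenoxide from deactivating ring A in the ring closure.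

Step 7
Reactants: 10 MOM-protected fluoro ketone; 8 aryl bromide
Product: 11 1-[2-fluoro-4-(methoxymethoxy)phenyl]-2-(ArB)ethanone
Conditions: Pd2(dba)3 (1.5 mol%), Xantphos (3.6 mol%), K3PO4, toluene, 80 °C, 10 in slight excess
Reagents that add atoms: none
Why: Palladium-catalysed α-arylation of a methyl ketone (oxidative addition of zerovalent palladium into C–Br, enolate binding, reductive elimination); phosphate is too poor a nucleophile to displace the fluoride, the bulky mono-arylated product resists a second arylation, and the hindered vinyl group should not enter a Heck reaction.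

Step 8
Reactants: 11 deoxybenzoin
Product: 12 2-diazo-1-[2-fluoro-4-(methoxymethoxy)phenyl]-2-(ArB)ethanone
Conditions: p-ABSA, DBU, MeCN, 0 °C → rt
Reagents that add atoms: 4-acetamidobenzenesulfonyl azide, CC(=O)Nc1ccc(cc1)S(=O)(=O)N=[N+]=[N-]
Why: Regitz diazo transfer: the methylene flanked by aryl and aroyl is acidic enough for DBU, its enolate attacks the terminal azide nitrogen, and the triazene collapses to the diazo ketone and the sulfonamide.

Step 9
Reactants: 12 diazo ketone; 13 4-methoxybenzyl alcohol; 14 formaldehyde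
Product: 16 (2R)-1-[2-fluoro-4-(methoxymethoxy)phenyl]-3-hydroxy-2-[(4-methoxybenzyl)oxy]-2-(ArB)propan-1-one, via alkoxy enol 15 (not isolated)
Conditions: Rh2(OAc)4 (2 mol%), TRIP (10 mol%, antipode giving (2R)-16), 13 (1.5 equiv), 14 (monomeric, THF solution, 8 equiv), 4 Å MS, CH2Cl2, −20 °C, slow addition of 12
Reagents that add atoms: none
Why: Rh2(OAc)4 decomposes 12 with loss of N2 to an electrophilic donor/acceptor carbene at the future C3, and the hydroxyl of 13 adds to it to give a protic oxonium ylide in equilibrium with alkoxy enol 15. The chiral phosphoric acid binds the enol OH through its P=O oxygen and activates formaldehyde through its acidic OH, so the aldol-type C2–C3 bond forms inside a hydrogen-bonded chiral assembly whose 3,3'-aryl walls decide which enol face is attacked and hence the (R) configuration of the new quaternary carbon. The closest known chemistry is the dirhodium/chiral phosphoric acid co-catalysed three-component coupling of aryl diazo carbonyl compounds, alcohols and aldehydes or imines through trapped oxonium ylides. No ring is closed; the step makes two bonds (C3–O and C2–C3) and the only stereocentre. It needs trapping to beat the 1,2-proton shift that would give plain O–H insertion, which excess monomeric formaldehyde, low temperature and slow addition of 12 should secure. It also needs the carbene to ignore the rest of the molecule: the acetonide puts a hydrogen-free quaternary carbon on the 2'-oxygen so no five-membered C–H insertion is possible, ring A carries fluorine and not an ether oxygen ortho to the acyl group so no cyclic oxonium ylide can form, and the hindered vinyl group sits meta to the carbene and out of reach.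

Step 10
Reactants: 16 three-component adduct
Product: 17 (3R)-7-(methoxymethoxy)-3-[(4-methoxybenzyl)oxy]-3-(ArB)-2,3-dihydro-4H-chromen-4-one
Conditions: Cs2CO3, DMF, 0 °C → rt
Reagents that add atoms: none
Why: Intramolecular nucleophilic aromatic substitution (addition–elimination, six-membered closure of O1–C8a): the primary alkoxide attacks the fluorine-bearing carbon ortho to the ketone; the tertiary oxygen is still a PMB ether so only the chromanone can form, C3 bears no hydrogen, and low temperature with a caesium counter-ion is chosen so that the irreversible closure outruns retro-aldol loss of formaldehyde.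

Step 11
Reactants: 17 PMB-protected chromanone
Product: 18 (3R)-3-hydroxy-7-(methoxymethoxy)-3-(ArB)-2,3-dihydro-4H-chromen-4-one
Conditions: DDQ, CH2Cl2/pH 7 buffer (10:1), 0 °C → rt
Reagents that add atoms: none
Why: Oxidative PMB ether cleavage: DDQ takes hydride from the electron-rich benzylic CH2 and water hydrolyses the oxocarbenium ion; no other benzylic or allylic C–H is present (C3 and the 1,1-dimethylallyl carbon are quaternary), and MOM and acetonide are inert.

Step 12
Reactants: 18 protected 3-hydroxychromanone
Product: 19 (3R)-3-[2,3-dihydroxy-4-methoxy-5-(2-methylbut-3-en-2-yl)phenyl]-3,7-dihydroxy-2,3-dihydro-4H-chromen-4-one (target)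
Conditions: TFA/H2O/CH2Cl2 (9:1:5), 0 °C → rt, Ar
Reagents that add atoms: none
Why: Acid hydrolysis of the aryl MOM acetal and the catechol ketal; the tertiary C3–OH is α to the ketone and so resists ionisation (dehydration to the isoflavone), the monosubstituted vinyl group has no ortho phenol to cyclise onto and should not be protonated in the short exposure, and C3 has no hydrogen, so its configuration is untouched.

**Compound list**

1 | pyrogallol | Oc1cccc(O)c1O | starting material
2 | 2,2-dimethyl-1,3-benzodioxol-4-ol | CC1(C)Oc2cccc(O)c2O1 | intermediate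
3 | prenyl bromide | CC(C)=CCBr | starting material
4 | 2,2-dimethyl-4-[(3-methylbut-2-en-1-yl)oxy]-1,3-benzodioxole | CC(C)=CCOc1cccc2OC(C)(C)Oc12 | intermediate
5 | 2,2-dimethyl-5-(2-methylbut-3-en-2-yl)-1,3-benzodioxol-4(5H)-one (ortho dienone, formed in the flask in step 3) | C=CC(C)(C)C1C=CC2=C(OC(C)(C)O2)C1=O | intermediate
6 | 2,2-dimethyl-5-(2-methylbut-3-en-2-yl)-1,3-benzodioxol-4-ol | C=CC(C)(C)c1ccc2OC(C)(C)Oc2c1O | intermediate
7 | 7-bromo-2,2-dimethyl-5-(2-methylbut-3-en-2-yl)-1,3-benzodioxol-4-ol | C=CC(C)(C)c1cc(Br)c2OC(C)(C)Oc2c1O | intermediate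
8 | 7-bromo-4-methoxy-2,2-dimethyl-5-(2-methylbut-3-en-2-yl)-1,3-benzodioxole | C=CC(C)(C)c1cc(Br)c2OC(C)(C)Oc2c1OC | intermediate
9 | 2'-fluoro-4'-hydroxyacetophenone | CC(=O)c1ccc(O)cc1F | starting material
10 | 1-[2-fluoro-4-(methoxymethoxy)phenyl]ethanone | CC(=O)c1ccc(OCOC)cc1F | intermediate
11 | 1-[2-fluoro-4-(methoxymethoxy)phenyl]-2-(ArB)ethanone | C=CC(C)(C)c1cc(CC(=O)c3ccc(OCOC)cc3F)c2OC(C)(C)Oc2c1OC | intermediate
12 | 2-diazo-1-[2-fluoro-4-(methoxymethoxy)phenyl]-2-(ArB)ethanone | C=CC(C)(C)c1cc(C(=[N+]=[N-])C(=O)c3ccc(OCOC)cc3F)c2OC(C)(C)Oc2c1OC | intermediate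
13 | 4-methoxybenzyl alcohol | COc1ccc(CO)cc1 | starting material
14 | formaldehyde | C=O | starting material
15 | 1-[2-fluoro-4-(methoxymethoxy)phenyl]-2-[(4-methoxybenzyl)oxy]-2-(ArB)ethen-1-ol (alkoxy enol, tautomer of the protic oxonium ylide, formed in the flask in step 9) | C=CC(C)(C)c1cc(C(OCc3ccc(OC)cc3)=C(O)c4ccc(OCOC)cc4F)c2OC(C)(C)Oc2c1OC | intermediate
16 | (2R)-1-[2-fluoro-4-(methoxymethoxy)phenyl]-3-hydroxy-2-[(4-methoxybenzyl)oxy]-2-(ArB)propan-1-one | C=CC(C)(C)c1cc([C@@](C(=O)c3ccc(OCOC)cc3F)(OCc3ccc(OC)cc3)CO)c2OC(C)(C)Oc2c1OC | intermediate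
17 | (3R)-7-(methoxymethoxy)-3-[(4-methoxybenzyl)oxy]-3-(ArB)-2,3-dihydro-4H-chromen-4-one | C=CC(C)(C)c1cc([C@@]3(OCc5ccc(OC)cc5)COc4cc(OCOC)ccc4C3=O)c2OC(C)(C)Oc2c1OC | intermediate
18 | (3R)-3-hydroxy-7-(methoxymethoxy)-3-(ArB)-2,3-dihydro-4H-chromen-4-one | C=CC(C)(C)c1cc([C@@]3(O)COc4cc(OCOC)ccc4C3=O)c2OC(C)(C)Oc2c1OC | intermediate
19 | (3R)-3-[2,3-dihydroxy-4-methoxy-5-(2-methylbut-3-en-2-yl)phenyl]-3,7-dihydroxy-2,3-dihydro-4H-chromen-4-one | C=CC(C)(C)c1cc([C@@]2(O)COc3cc(O)ccc3C2=O)c(O)c(O)c1OC | target

**Step count.** Total: 12 steps. Longest linear sequence: 11 steps (pyrogallol 1 to target 19 through steps 1–5 and 7–12; the ring-A branch contributes step 6).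

**Steps most likely to fail**

1. Step 9. The 1,2-proton shift within the ylide may outpace capture by formaldehyde, so that simple O–H insertion results, and face discrimination may be weak because formaldehyde offers the acid no substituent to hold. The fallback sets out from 11 and comes back at 18. Treating 11 with one equivalent of aqueous formaldehyde and K2CO3 in DMF should hydroxymethylate the acidic methylene to give 1-[2-fluoro-4-(methoxymethoxy)phenyl]-3-hydroxy-2-(ArB)propan-1-one F1, which is not isolated. Its alkoxide displaces the fluoride in the same flask to give racemic 7-(methoxymethoxy)-3-(ArB)-2,3-dihydro-4H-chromen-4-one F2. The sodium enolate of F2 (NaHMDS, THF, −78 °C) is then oxidised with an enantiopure [(8,8-dichlorocamphoryl)sulfonyl]oxaziridine (asymmetric enolate hydroxylation; the antipode is chosen to give 3R, with enrichment by crystallisation if needed). This gives 18 directly and replaces steps 8–11.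

2. Step 10. Retro-aldol loss of formaldehyde from the primary alkoxide may compete with ring closure, lowering the yield and, through re-addition, the enantiomeric purity. The fallback sets out from 16 and comes back at 17, and closes the ring under neutral conditions at O1–C2 instead. The primary alcohol is silylated (TBSCl, imidazole, DMF) to give (2R)-3-[(tert-butyldimethylsilyl)oxy]-1-[2-fluoro-4-(methoxymethoxy)phenyl]-2-[(4-methoxybenzyl)oxy]-2-(ArB)propan-1-one F3, which has no free hydroxyl and so cannot undergo retro-aldol. The fluoride is displaced by the hydroxide surrogate 2-(methylsulfonyl)ethanol with NaH in DMF; the aryl 2-(methylsulfonyl)ethyl ether F4, not isolated, eliminates methyl vinyl sulfone to leave the ortho-hydroxy ketone (2R)-3-[(tert-butyldimethylsilyl)oxy]-1-[2-hydroxy-4-(methoxymethoxy)phenyl]-2-[(4-methoxybenzyl)oxy]-2-(ArB)propan-1-one F5. HF·pyridine in THF removes the silyl group to give (2R)-3-hydroxy-1-[2-hydroxy-4-(methoxymethoxy)phenyl]-2-[(4-methoxybenzyl)oxy]-2-(ArB)propan-1-one F6. Mitsunobu etherification (PPh3, DIAD, THF), with the phenol attacking the activated primary carbon, then gives 17.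

3. Step 3. The prenyl group may migrate on to the open para carbon C7 through a Cope shift of the dienone formed at the oxygen-bearing ortho carbon, and some prenyl may be lost thermally. The fallback sets out from 2 and comes back at 7. Phenol 2 is brominated first (NBS, MeCN, −30 °C), para to the hydroxyl, to give 7-bromo-2,2-dimethyl-1,3-benzodioxol-4-ol F7. O-Prenylation with 3 (K2CO3, acetone) gives 7-bromo-2,2-dimethyl-4-[(3-methylbut-2-en-1-yl)oxy]-1,3-benzodioxole F8. Heating in PhNEt2 then rearranges F8 through the bromo dienone 7-bromo-2,2-dimethyl-5-(2-methylbut-3-en-2-yl)-1,3-benzodioxol-4(5H)-one F9, not isolated. With the para carbon occupied by the bromine that is needed anyway, the rearrangement can only end at C5 and gives 7, replacing steps 2–4 by three steps.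

Further compounds
F1 | step 9 | 1-[2-fluoro-4-(methoxymethoxy)phenyl]-3-hydroxy-2-(ArB)propan-1-one (racemic, not isolated) | C=CC(C)(C)c1cc(C(CO)C(=O)c3ccc(OCOC)cc3F)c2OC(C)(C)Oc2c1OC
F2 | step 9 | 7-(methoxymethoxy)-3-(ArB)-2,3-dihydro-4H-chromen-4-one (racemic) | C=CC(C)(C)c1cc(C3COc4cc(OCOC)ccc4C3=O)c2OC(C)(C)Oc2c1OC
F3 | step 10 | (2R)-3-[(tert-butyldimethylsilyl)oxy]-1-[2-fluoro-4-(methoxymethoxy)phenyl]-2-[(4-methoxybenzyl)oxy]-2-(ArB)propan-1-one | C=CC(C)(C)c1cc([C@@](C(=O)c3ccc(OCOC)cc3F)(OCc3ccc(OC)cc3)CO[Si](C)(C)C(C)(C)C)c2OC(C)(C)Oc2c1OC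
F4 | step 10 | (2R)-3-[(tert-butyldimethylsilyl)oxy]-1-{4-(methoxymethoxy)-2-[2-(methylsulfonyl)ethoxy]phenyl}-2-[(4-methoxybenzyl)oxy]-2-(ArB)propan-1-one (not isolated) | C=CC(C)(C)c1cc([C@@](C(=O)c3ccc(OCOC)cc3OCCS(C)(=O)=O)(OCc3ccc(OC)cc3)CO[Si](C)(C)C(C)(C)C)c2OC(C)(C)Oc2c1OC
F5 | step 10 | (2R)-3-[(tert-butyldimethylsilyl)oxy]-1-[2-hydroxy-4-(methoxymethoxy)phenyl]-2-[(4-methoxybenzyl)oxy]-2-(ArB)propan-1-one | C=CC(C)(C)c1cc([C@@](C(=O)c3ccc(OCOC)cc3O)(OCc3ccc(OC)cc3)CO[Si](C)(C)C(C)(C)C)c2OC(C)(C)Oc2c1OC
F6 | step 10 | (2R)-3-hydroxy-1-[2-hydroxy-4-(methoxymethoxy)phenyl]-2-[(4-methoxybenzyl)oxy]-2-(ArB)propan-1-one | C=CC(C)(C)c1cc([C@@](C(=O)c3ccc(OCOC)cc3O)(OCc3ccc(OC)cc3)CO)c2OC(C)(C)Oc2c1OC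
F7 | step 3 | 7-bromo-2,2-dimethyl-1,3-benzodioxol-4-ol | CC1(C)Oc2c(Br)ccc(O)c2O1
F8 | step 3 | 7-bromo-2,2-dimethyl-4-[(3-methylbut-2-en-1-yl)oxy]-1,3-benzodioxole | CC(C)=CCOc1ccc(Br)c2OC(C)(C)Oc12
F9 | step 3 | 7-bromo-2,2-dimethyl-5-(2-methylbut-3-en-2-yl)-1,3-benzodioxol-4(5H)-one (not isolated) | C=CC(C)(C)C1C=C(Br)C2=C(OC(C)(C)O2)C1=O
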